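**The bar.** A catalyst cannot move a balance; it can move the time taken to reach it. So I put two questions to the flask: where its balance lay, and whether 8.0 h was time enough to get there.

in all of them: starting material 0.50 M; free catalyst 12 mM

| run | partner | protic impurity | remark | time |
|---|---|---|---|---|
| eta | 0.55 M | 5 mM | run made earlier |  |
| gamma | 0.55 M | 7.5 mM | run made earlier |  |
| flask | 0.550 M | 10.0 mM |  | 8.0 h |

| run | time / h | uncatalysed product / % | starting material / % | target / % | isomer of the product / % |
|---|---|---|---|---|---|
| eta | 0.417 | 0.7 | 45.4 | 33.8 | 17.6 |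
| eta | 1.33 | 1.1 | 34.5 | 38.8 | 26.3 |
| eta | 2.50 | 0.9 | 31.6 | 37.7 | 27.5 |
| eta | 3.00 | 1.5 | 32.0 | 37.2 | 28.5 |
| eta | 5.00 | 2.2 | 31.3 | 36.5 | 29.1 |
| eta | 6.00 | 3.7 | 31.9 | 35.7 | 28.6 |
| eta | 8.00 | 3.6 | 30.4 | 35.4 | 29.0 |
| gamma | 1.00 | 0.6 | 33.6 | 39.3 | 23.9 |
| gamma | 2.50 | 0.8 | 31.3 | 36.9 | 27.5 |
| gamma | 3.00 | 1.6 | 30.9 | 37.1 | 27.6 |
| gamma | 5.00 | 2.4 | 31.1 | 35.4 | 29.3 |
| gamma | 6.00 | 3.3 | 31.2 | 35.8 | 27.8 |
| gamma | 8.00 | 3.3 | 30.7 | 36.1 | 27.7 |

(readings scatter by 0.5 percentage points)

1. the largest share of what was charged as starting material, at 8.0 h belongs to (target / starting material / uncatalysed product / isomer of the product)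
2. the largest share itself, whichever of these holds it, in percent of the starting material charged



**The balance.** From the last reading of the gamma run, the nearest neighbour, I took 2.74: this is the pull, target over starting material, divided by partner left in charges of starting material, a mass-action ratio. The eta run, with less protic impurity, gave 2.77, so I saw no shift of the pull with impurity in these two readings.

**The time.** I counted turnovers against a harsh case, one catalyst lost per impurity, which leaves the flask 16.7 % of its catalyst and gamma 37.5 %. On that count, an estimate, gamma's survivors turned over at 70.9 h⁻¹ up to its first reading, while the flask's survivors needed 21.0 h⁻¹ to reach gamma's products in time. So I expected the flask to end where gamma ended, short by its extra impurity, 0.500 % of the starting material charged. Booking that against gamma's target, I committed to 35.6 %.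

**The forecast.** It named target at 36.5 %, higher than my figure, and wrote that “the plateau doesn't move with impurity”.

**The result.** The flask gave target at 34.9 %, ahead of starting material at 30.5 % and isomer of the product at 28.1 %.

    starting material + free catalyst → spent catalyst (k = 0.398 M⁻¹ h⁻¹)
    starting material + partner ⇌ target (K = 5.22 M⁻¹, k = 3.85 M⁻¹ h⁻¹)
    target + free catalyst ⇌ isomer of the product + free catalyst, rate k3*[free catalyst]*[target] forward; the back reaction follows from the equilibrium constant (k = 6.80 M⁻¹ h⁻¹)
    starting material + partner ⇌ isomer of the product (K = 4.20 M⁻¹, k = 1.93 M⁻¹ h⁻¹)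
    starting material + protic impurity → quenched substrate (k = 41.4 M⁻¹ h⁻¹)
    starting material + partner → uncatalysed product (k = 0.0548 M⁻¹ h⁻¹)

**The pull again.** Free catalyst in the flask stood at 58.7 % of its charge at 8.00 h, above the harsh case of 16.7 %. The flask's pull came to 2.63, against 2.74 read from gamma's last reading. A further flask with 2.2 M of partner, 4.40 equiv, showed a pull of 2.63, with starting material at 5.29 % and target at 48.4 %.

All runs were generated by integration from invented constants, noise included.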